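## Retrosynthetic overview

1. The only ring (the cyclohexenone) is made last: a base-mediated intramolecular Knoevenagel-type aldol cyclodehydration of the complete acyclic 1,5-diketone amide, the way the polyketide chain is thought to close in nature.
2. The diketone comes from oxidation of a homoallylic alcohol made by α-chloroallylboration of (S)-2-methyl-5-oxohexanal; this one event forms the C–C bond and the (E)-chloroalkene.
3. The α-chloroallylboronate comes from the N-propargyl amide by copper-catalysed α-hydroboration and Matteson homologation with LiCHCl2.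
4. (S)-2-Methyl-5-oxohexanal (the ring methyl stereocentre) comes from propanal and methyl vinyl ketone by enamine catalysis.
5. The amide comes from propargylamine and (4E,7S)-7-methoxydodec-4-enoic acid, itself from (S)-epichlorohydrin, n-BuMgCl and pent-4-ynoic acid.

Assumption: the SMILES is read as 4E,7S in the acyl chain, E at the chloroalkene (Cl cis to the ring) and S at the ring carbon that carries the methyl group next to the ketone.

## Route

Step 1
Reactants: 1 (S)-epichlorohydrin; 2 n-butylmagnesium chloride
Product: 4 (S)-2-pentyloxirane, via (S)-1-chloroheptan-2-ol 3 (not isolated)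
Conditions: CuBr·SMe2 (5 mol %), THF, −40 → 0 °C; then 4 M aq NaOH, rt
Reagents that add atoms: none
Why: Copper-catalysed Grignard opening of the epoxide at its CH2 carbon (faster than direct displacement of chloride) gives the chlorohydrin, which closes under NaOH by intramolecular Williamson etherification onto the CH2Cl carbon; no bond to the stereocentre is made or broken, so the S configuration of 1 is carried into 4.

Step 2
Reactants: 4 (S)-2-pentyloxirane; 5 pent-4-ynoic acid
Product: 8 (S)-7-methoxydodec-4-ynoic acid, via dilithium (S)-7-oxidododec-4-ynoate 6 (not isolated), via methyl (S)-7-methoxydodec-4-ynoate 7 (not isolated)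
Conditions: 5 (1.3 equiv), n-BuLi (2.6 equiv), THF/DMPU 4:1, −78 → 0 °C; 4, 0 → 45 °C; MeI (8 equiv), 0 → 40 °C; then aq LiOH, MeOH, rt; HCl to pH 3
Reagents that add atoms: iodomethane (CI); lithium hydroxide ([Li+].[OH-])
Why: The acetylide–carboxylate dianion of 5 opens the terminal epoxide by SN2 at the CH2 carbon (stereocentre untouched), the lithium alkoxide and carboxylate so formed are both O-methylated by MeI in the dipolar medium (Williamson etherification and esterification), and only the ester is then saponified.

Step 3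
Reactants: 8 (S)-7-methoxydodec-4-ynoic acid
Product: 9 (4E,7S)-7-methoxydodec-4-enoic acid
Conditions: Li (8 equiv), NH3(l)/THF, −33 °C; solid NH4Cl
Reagents that add atoms: none
Why: Dissolving-metal (Birch-type) reduction of the isolated alkyne runs through a vinyl radical anion and vinyl anion that adopt the trans geometry before protonation, giving the 4E alkene only, while the carboxylate and the homopropargylic methyl ether are inert.

Step 4
Reactants: 9 (4E,7S)-7-methoxydodec-4-enoic acid; 10 prop-2-yn-1-amine
Product: 11 (4E,7S)-7-methoxy-N-(prop-2-yn-1-yl)dodec-4-enamide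
Conditions: EDC·HCl (1.3 equiv), HOBt (1.2 equiv), i-Pr2NEt, CH2Cl2, 0 °C → rt
Reagents that add atoms: none
Why: Standard carbodiimide/HOBt amide coupling of an unhindered acid and a primary amine; nothing else in either partner reacts and no stereocentre is involved.

Step 5
Reactants: 11 (4E,7S)-7-methoxy-N-(prop-2-yn-1-yl)dodec-4-enamide
Product: 12 (4E,7S)-7-methoxy-N-[2-(4,4,5,5-tetramethyl-1,3,2-dioxaborolan-2-yl)prop-2-en-1-yl]dodec-4-enamide
Conditions: (SIMes)CuCl, i.e. chloro[1,3-bis(2,4,6-trimethylphenyl)imidazolidin-2-ylidene]copper (5 mol %), NaOt-Bu (5 mol %), B2pin2 (1.1 equiv), MeOH (2 equiv), THF, −50 → −15 °C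
Reagents that add atoms: bis(pinacolato)diboron (CC1(C)OB(OC1(C)C)B1OC(C)(C)C(C)(C)O1)
Why: NHC–copper-catalysed protoboration of the terminal alkyne: syn addition of Cu–Bpin puts boron on the internal carbon when an N-aryl carbene ligand and a propargylic amide substituent are combined, and methanol protonates the alkenylcopper, while the remote unactivated E-alkene does not react.

Step 6
Reactants: 12 (4E,7S)-7-methoxy-N-[2-(4,4,5,5-tetramethyl-1,3,2-dioxaborolan-2-yl)prop-2-en-1-yl]dodec-4-enamide
Product: 14 (4E,7S)-N-[3-chloro-2-methylidene-3-(4,4,5,5-tetramethyl-1,3,2-dioxaborolan-2-yl)propyl]-7-methoxydodec-4-enamide, via dilithium dichloromethylborate complex 13 (not isolated)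
Conditions: CH2Cl2 (3 equiv), n-BuLi (2.3 equiv), THF, −100 °C; add 12; ZnCl2 (2.5 equiv), −100 °C → rt; aq NH4Cl; used at once
Reagents that add atoms: dichloromethyllithium ([Li]C(Cl)Cl), made in the flask from dichloromethane (ClCCl) and n-butyllithium ([Li]CCCC)
Why: Matteson homologation: LiCHCl2 adds to boron (the first equivalent is spent on the amide N–H) and ZnCl2-assisted 1,2-migration of the alkenyl group with loss of chloride inserts one CHCl unit to give the α-chloroallylboronate, whose configuration at C–Cl does not matter because that carbon becomes sp2 in step 8.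

Step 7
Reactants: 15 propanal; 16 but-3-en-2-one
Product: 17 (S)-2-methyl-5-oxohexanal
Conditions: (R)-2-(methoxydiphenylmethyl)pyrrolidine (5 mol %), ethyl 3,4-dihydroxybenzoate (20 mol %), 16 (1.5 equiv), neat, 4 °C, 36 h
Reagents that add atoms: none
Why: Enamine-catalysed asymmetric Michael addition: the E-enamine of propanal is shielded on one face by the methoxydiphenylmethyl group of the R catalyst, so the enone adds to the other face and C2 (the later ring methyl carbon) is formed S in about 95% ee.

Step 8
Reactants: 14 (4E,7S)-N-[3-chloro-2-methylidene-3-(4,4,5,5-tetramethyl-1,3,2-dioxaborolan-2-yl)propyl]-7-methoxydodec-4-enamide; 17 (S)-2-methyl-5-oxohexanal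
Product: 19 (4E,7S)-N-[(2E,5S)-2-(chloromethylidene)-4-hydroxy-5-methyl-8-oxononyl]-7-methoxydodec-4-enamide, via pinacol borate ester 18 (not isolated)
Conditions: 17 (1.5 equiv), toluene (1 M), 4 Å MS, rt → 40 °C, 48 h; then aq NaHCO3
Reagents that add atoms: none
Why: Hoffmann-type α-chloroallylboration through a closed six-membered chair transition state attacks only the aldehyde (not the ketone) with allylic transposition, and the α-chlorine sits axial (reinforced by 1,2-allylic strain with the amidomethyl group) so that Cl ends up cis to the new CH2–CH(OH) branch, i.e. the E-chloroalkene; the carbinol carbon forms as a mixture that is erased in step 9 and the α-methyl stereocentre is not enolised under these neutral conditions.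

Step 9
Reactants: 19 (4E,7S)-N-[(2E,5S)-2-(chloromethylidene)-4-hydroxy-5-methyl-8-oxononyl]-7-methoxydodec-4-enamide
Product: 20 (4E,7S)-N-[(2E,5S)-2-(chloromethylidene)-5-methyl-4,8-dioxononyl]-7-methoxydodec-4-enamide
Conditions: Dess–Martin periodinane (1.3 equiv), NaHCO3 (5 equiv), CH2Cl2, 0 °C → rt; aq Na2S2O3
Reagents that add atoms: none
Why: Buffered Dess–Martin oxidation of the secondary alcohol (drawn out of its hemiketal equilibrium with the methyl ketone) gives the β,γ-unsaturated ketone under conditions that neither move the double bond into conjugation nor epimerise the adjacent methyl stereocentre.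

Step 10
Reactants: 20 (4E,7S)-N-[(2E,5S)-2-(chloromethylidene)-5-methyl-4,8-dioxononyl]-7-methoxydodec-4-enamide
Product: 22 (4E,7S)-N-[(2E)-3-chloro-2-[(5S)-2,5-dimethyl-6-oxocyclohex-1-en-1-yl]prop-2-en-1-yl]-7-methoxydodec-4-enamide, via β-hydroxy ketone 21 (not isolated)
Conditions: DBU (1.0 equiv), toluene, 4 Å MS, 0 → 40 °C
Reagents that add atoms: none
Why: Biomimetic intramolecular Knoevenagel-type aldol condensation: DBU removes only the doubly activated hydrogen between the ketone and the chloroalkene (several pKa units more acidic than the methyl-ketone hydrogens and the hydrogen at the methyl stereocentre), the dienolate attacks the methyl ketone through its α-carbon in a six-membered closure, and irreversible E1cB loss of water gives the tetrasubstituted enone; no new stereocentre is formed and the chloroalkene geometry is not touched.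

## Compound list

1 | (S)-epichlorohydrin | ClC[C@@H]1CO1 | starting material
2 | n-butylmagnesium chloride | CCCC[Mg]Cl | starting material
3 | (S)-1-chloroheptan-2-ol (formed as its magnesium alkoxide) | CCCCC[C@H](O)CCl | intermediate
4 | (S)-2-pentyloxirane | CCCCC[C@H]1CO1 | intermediate
5 | pent-4-ynoic acid | C#CCCC(=O)O | starting material
6 | dilithium (S)-7-oxidododec-4-ynoate | CCCCC[C@H]([O-])CC#CCCC(=O)[O-].[Li+].[Li+] | intermediate
7 | methyl (S)-7-methoxydodec-4-ynoate | CCCCC[C@H](OC)CC#CCCC(=O)OC | intermediate
8 | (S)-7-methoxydodec-4-ynoic acid | CCCCC[C@H](OC)CC#CCCC(=O)O | intermediate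
9 | (4E,7S)-7-methoxydodec-4-enoic acid | CCCCC[C@@H](C/C=C/CCC(=O)O)OC | intermediate
10 | prop-2-yn-1-amine (propargylamine) | C#CCN | starting material
11 | (4E,7S)-7-methoxy-N-(prop-2-yn-1-yl)dodec-4-enamide | CCCCC[C@@H](C/C=C/CCC(=O)NCC#C)OC | intermediate
12 | (4E,7S)-7-methoxy-N-[2-(4,4,5,5-tetramethyl-1,3,2-dioxaborolan-2-yl)prop-2-en-1-yl]dodec-4-enamide | CCCCC[C@@H](C/C=C/CCC(=O)NCC(=C)B1OC(C)(C)C(C)(C)O1)OC | intermediate
13 | dilithium salt of the N-deprotonated (dichloromethyl)borate complex of 12 | CCCCC[C@@H](C/C=C/CCC(=O)[N-]CC(=C)[B-]1(C(Cl)Cl)OC(C)(C)C(C)(C)O1)OC.[Li+].[Li+] | intermediate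
14 | (4E,7S)-N-[3-chloro-2-methylidene-3-(4,4,5,5-tetramethyl-1,3,2-dioxaborolan-2-yl)propyl]-7-methoxydodec-4-enamide (both epimers at C–Cl) | CCCCC[C@@H](C/C=C/CCC(=O)NCC(=C)C(Cl)B1OC(C)(C)C(C)(C)O1)OC | intermediate
15 | propanal | CCC=O | starting material
16 | but-3-en-2-one (methyl vinyl ketone) | CC(=O)C=C | starting material
17 | (S)-2-methyl-5-oxohexanal | CC(=O)CC[C@H](C)C=O | intermediate
18 | pinacol borate ester of 19 (O–Bpin on the new carbinol, both carbinol epimers) | CCCCC[C@@H](C/C=C/CCC(=O)NC/C(=C/Cl)CC(OB1OC(C)(C)C(C)(C)O1)[C@@H](C)CCC(C)=O)OC | intermediate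
19 | (4E,7S)-N-[(2E,5S)-2-(chloromethylidene)-4-hydroxy-5-methyl-8-oxononyl]-7-methoxydodec-4-enamide (both carbinol epimers) | CCCCC[C@@H](C/C=C/CCC(=O)NC/C(=C/Cl)CC(O)[C@@H](C)CCC(C)=O)OC | intermediate
20 | (4E,7S)-N-[(2E,5S)-2-(chloromethylidene)-5-methyl-4,8-dioxononyl]-7-methoxydodec-4-enamide | CCCCC[C@@H](C/C=C/CCC(=O)NC/C(=C/Cl)CC(=O)[C@@H](C)CCC(C)=O)OC | intermediate
21 | (4E,7S)-N-[(2E)-3-chloro-2-[(5S)-2-hydroxy-2,5-dimethyl-6-oxocyclohexyl]prop-2-en-1-yl]-7-methoxydodec-4-enamide (diastereomers at the two new ring carbons) | CCCCC[C@@H](C/C=C/CCC(=O)NC/C(=C/Cl)C1C(C)(O)CC[C@H](C)C1=O)OC | intermediate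
22 | (4E,7S)-N-[(2E)-3-chloro-2-[(5S)-2,5-dimethyl-6-oxocyclohex-1-en-1-yl]prop-2-en-1-yl]-7-methoxydodec-4-enamide | CCCCC[C@@H](C/C=C/CCC(=O)NC/C(=C/Cl)C1=C(C)CC[C@H](C)C1=O)OC | target

## Step count and risks

Total steps: 10. Longest linear sequence: 9 (steps 1–6, 8, 9, 10); step 7 is a one-step side branch.

**Step 10 (ring closure) – most likely to fail.** The base may move the β,γ-double bond into conjugation (giving an allylic chloride), the reaction may stall at aldol 21, or longer exposure may epimerise the methyl stereocentre; epimerisation would show as a second diastereomer because the 7S centre is fixed. Fallback: set out from diketone 20 and separate C–C bond formation from dehydration. Soft enolisation with TiCl4/i-Pr2NEt (CH2Cl2, −78 °C) forms the titanium enolate on the chloroallyl side and the intramolecular aldol is quenched cold, so that β-hydroxy ketone 21 is isolated. Acetylation (Ac2O, DMAP, pyridine, 0 °C) gives the tertiary acetate (4E,7S)-N-[(2E)-2-[(5S)-2-acetoxy-2,5-dimethyl-6-oxocyclohexyl]-3-chloroprop-2-en-1-yl]-7-methoxydodec-4-enamide F1, and brief treatment with DBU (CH2Cl2, 0 °C) expels acetate by E1cB to come back to the route at target 22.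

**Step 6 (Matteson homologation beside a free amide N–H).** The lithium amidate may chelate boron and block addition of LiCHCl2, or later displace the new α-chloride. Fallback: build the same borate from the other side. Set out from acid 9 and couple it (EDC·HCl, HOBt, CH2Cl2) with 2-bromoallylamine to give (4E,7S)-N-(2-bromoprop-2-en-1-yl)-7-methoxydodec-4-enamide F2. MeLi (1 equiv) and then t-BuLi (2 equiv, THF, −78 °C) give (4E,7S)-N-lithio-N-(2-lithioprop-2-en-1-yl)-7-methoxydodec-4-enamide F3, which is added to commercial 2-(dichloromethyl)-4,4,5,5-tetramethyl-1,3,2-dioxaborolane. This comes back to the route at borate 13, which rearranges to 14 with ZnCl2 as in step 6; the carbenoid never meets the N–H and boron is attacked intermolecularly.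

**Step 2 (one-pot epoxide opening, O-methylation and saponification).** The dianion of 5 is poorly soluble and may open the epoxide slowly, and the lithium alkoxide may methylate incompletely. Fallback: set out from epoxide 4 and use a neutral alkyne partner under Lewis-acid activation. Lithiated tert-butyl(dimethyl)(pent-4-yn-1-yloxy)silane with BF3·OEt2 (THF, −78 °C) gives (S)-1-[tert-butyl(dimethyl)silyloxy]dodec-4-yn-7-ol F4. NaH/MeI (THF) gives tert-butyl{[(7S)-7-methoxydodec-4-yn-1-yl]oxy}dimethylsilane F5. Jones oxidation (CrO3, H2SO4, acetone, 0 °C) removes the silyl group and oxidises the primary alcohol, coming back to the route at acid 8.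

Further compounds
F1 | step 10 | (4E,7S)-N-[(2E)-2-[(5S)-2-acetoxy-2,5-dimethyl-6-oxocyclohexyl]-3-chloroprop-2-en-1-yl]-7-methoxydodec-4-enamide | CCCCC[C@@H](C/C=C/CCC(=O)NC/C(=C/Cl)C1C(C)(OC(C)=O)CC[C@H](C)C1=O)OC
F2 | step 6 | (4E,7S)-N-(2-bromoprop-2-en-1-yl)-7-methoxydodec-4-enamide | CCCCC[C@@H](C/C=C/CCC(=O)NCC(Br)=C)OC
F3 | step 6 | (4E,7S)-N-lithio-N-(2-lithioprop-2-en-1-yl)-7-methoxydodec-4-enamide | CCCCC[C@@H](C/C=C/CCC(=O)N([Li])CC(=C)[Li])OC
F4 | step 2 | (S)-1-[tert-butyl(dimethyl)silyloxy]dodec-4-yn-7-ol | CCCCC[C@H](O)CC#CCCCO[Si](C)(C)C(C)(C)C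
F5 | step 2 | tert-butyl{[(7S)-7-methoxydodec-4-yn-1-yl]oxy}dimethylsilane | CCCCC[C@H](OC)CC#CCCCO[Si](C)(C)C(C)(C)C
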